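**Strategy.** Numbering follows the decalin: ring A = C1–C5/C10, ring B = C5–C10, C4 bears the exocyclic CH2 (C11), C9 the methyl and the quinonylmethyl group. Everything rests on opening ring B at C5–C6: C5 is a quaternary carbon next to C4, which can be a ketone before it becomes C=CH2, and C6 is an unfunctionalised CH2. The thermodynamic enolate of a ring-A 2-methylcyclohexanone that carries the C9–C8–C7–C6–OTs chain on C10 is alkylated intramolecularly; one operation closes ring B, creates quaternary C5 and fixes the cis fusion by relay from C10. C8 is bought, C10 comes from a CBS/Claisen chirality transfer, C9 from a lactone alkylation.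

Key step: step 13

Remark: compounds 1, 6 and 11 are taken as commercial; "Ar" below is 2,3,5,6-tetramethoxyphenyl; the C5 configuration drawn for 21–23 is the one expected from hydroboration and is lost in enolate 24.

Step 1
Reactants: 1 methyl (R)-3-methylglutarate
Product: 3 (R)-4-methyltetrahydro-2H-pyran-2-one, via methyl (R)-5-hydroxy-3-methylpentanoate 2 (not isolated)
Conditions: BH3·SMe2, THF, 0 °C to rt; MeOH quench; then TsOH (cat.), toluene, 60 °C
Reagents that add atoms: none
Why: Chemoselective borane reduction of the carboxylic acid beside the methyl ester, then acid-catalysed lactonisation; the bought C8 stereocentre is not touched.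

Step 2
Reactants: 3 (R)-4-methyltetrahydro-2H-pyran-2-one
Product: 5 (R)-2,2-dimethoxy-4-methyltetrahydro-2H-pyran, via O-methyl lactonium tetrafluoroborate 4 (not isolated)
Conditions: Me3OBF4, CH2Cl2, rt; then NaOMe, MeOH, −40 °C to 0 °C
Reagents that add atoms: trimethyloxonium tetrafluoroborate, C[O+](C)C.F[B-](F)(F)F; sodium methoxide, [Na+].[O-]C
Why: Meerwein O-methylation of the lactone carbonyl and capture of the dialkoxycarbenium ion by methoxide should give the cyclic ortho ester (ortholactone) needed for a Johnson-type Claisen rearrangement.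

Step 3
Reactants: 6 2-methylcyclohex-2-en-1-one
Product: 7 (S)-2-methylcyclohex-2-en-1-ol
Conditions: (R)-2-methyl-CBS-oxazaborolidine (10 mol %), BH3·SMe2, THF, −20 °C
Reagents that add atoms: none
Why: Corey–Bakshi–Shibata reduction in which the 2-methylalkenyl arm acts as the large group, so the catalyst antipode is chosen to deliver hydride to the face that gives the (S)-carbinol, the source of the C10 configuration.

Step 4
Reactants: 5 (R)-2,2-dimethoxy-4-methyltetrahydro-2H-pyran; 7 (S)-2-methylcyclohex-2-en-1-ol
Product: 10 (4R)-4-methyl-3-[(1S)-2-methylcyclohex-2-en-1-yl]tetrahydro-2H-pyran-2-one (3,4-trans expected as major), via mixed ortholactone 8 (not isolated), via cyclic ketene acetal 9 (not isolated)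
Conditions: pivalic acid (10 mol %), xylene, 140 °C, MeOH distilled off
Reagents that add atoms: none
Why: Johnson (ortho ester) Claisen rearrangement in its ortholactone form: alcohol exchange, loss of methanol to the ketene acetal and a [3,3] shift that forms C9–C10 on the ring face that carried the C–O bond (suprafacial 1,3-chirality transfer), which sets C10; the C9 configuration formed here is erased in step 7.

Step 5
Reactants: 11 1,2,4,5-tetramethoxybenzene
Product: 13 (2,3,5,6-tetramethoxyphenyl)methanol, via aryllithium 12 (not isolated)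
Conditions: n-BuLi, TMEDA, THF, 0 °C; then (CH2O)n, 0 °C to rt
Reagents that add atoms: paraformaldehyde (as formaldehyde), C=O
Why: Directed ortho-lithiation between two methoxy groups (the two free ring positions are equivalent) followed by hydroxymethylation.

Step 6
Reactants: 13 (2,3,5,6-tetramethoxyphenyl)methanol
Product: 14 3-(bromomethyl)-1,2,4,5-tetramethoxybenzene
Conditions: PBr3, Et2O, 0 °C
Reagents that add atoms: phosphorus tribromide, BrP(Br)Br
Why: Standard conversion of a benzylic alcohol into the bromide; the product is used directly.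

Step 7
Reactants: 10 (4R)-4-methyl-3-[(1S)-2-methylcyclohex-2-en-1-yl]tetrahydro-2H-pyran-2-one; 14 3-(bromomethyl)-1,2,4,5-tetramethoxybenzene
Product: 16 4-methyl-3-(2-methylcyclohex-2-en-1-yl)-3-(2,3,5,6-tetramethoxybenzyl)tetrahydro-2H-pyran-2-one (benzyl trans to the 4-methyl; C8/C9/C10 as in the target), via lithium enolate 15 (not isolated)
Conditions: LiN(i-Pr)2, THF, −78 °C; then 14, DMPU, −78 °C to −20 °C
Reagents that add atoms: none
Why: SN2 alkylation of the tetrasubstituted lactone enolate by a reactive benzylic bromide; to avoid A(1,2) strain with the C9 substituent the C8 methyl should sit pseudoaxial and shield one face, so the benzyl group should enter anti to it and set quaternary C9 (CH2Ar trans, ring-A carbon cis to the C8 methyl).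

Step 8
Reactants: 16 benzylated lactone
Product: 17 lactol (3-substituted 4-methyltetrahydro-2H-pyran-2-ol; anomer mixture)
Conditions: i-Bu2AlH, CH2Cl2, −78 °C
Reagents that add atoms: none
Why: Partial reduction of the lactone, whose tetrahedral aluminate is stable at low temperature, stops at the lactol.

Step 9
Reactants: 17 lactol
Product: 19 (3R,4R)-3-methyl-4-[(1R)-2-methylcyclohex-2-en-1-yl]-4-methyl-5-Ar-pentan-1-ol (C9 now carries CH3 and CH2Ar), via hydrazone 18 (not isolated)
Conditions: N2H4·H2O, KOH, diethylene glycol, 130 °C then 200 °C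
Reagents that add atoms: none
Why: Wolff–Kishner (Huang-Minlon) reduction of the open hydroxy aldehyde form turns the former lactone carbon into the C9 methyl group and frees the C6 alcohol; quaternary C9 cannot epimerise.

Step 10
Reactants: 19 primary alcohol
Product: 20 primary tosylate of 19
Conditions: TsCl, pyridine, CH2Cl2, 0 °C
Reagents that add atoms: p-toluenesulfonyl chloride, Cc1ccc(cc1)S(Cl)(=O)=O
Why: Sulfonylation of the unhindered primary alcohol installs the leaving group on C6.

Step 11
Reactants: 20 tosylate
Product: 22 ring-A secondary alcohol (OH on C4; H on C5), via alkylborane 21 (not isolated)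
Conditions: BH3·THF, THF, 0 °C to rt; then NaOH (aq.), H2O2, 0 °C
Reagents that add atoms: hydrogen peroxide, OO
Why: Hydroboration–oxidation places boron, then oxygen, on the less substituted C4 by syn addition anti to the bulky C10 substituent; the new C4 and C5 centres are transient and the primary tosylate is inert to borane.

Step 12
Reactants: 22 secondary alcohol
Product: 23 keto tosylate (2-methylcyclohexanone with the C9–C6 chain on C10)
Conditions: Dess–Martin periodinane, NaHCO3, CH2Cl2, rt
Reagents that add atoms: none
Why: Dess–Martin oxidation under buffered, non-basic conditions gives the ring-A ketone without touching the tosylate or the electron-rich arene.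

Step 13
Reactants: 23 keto tosylate
Product: 25 cis-fused decalone (C4 ketone; all four stereocentres as in the target), via potassium enolate 24 (not isolated)
Conditions: KOt-Bu, t-BuOH/THF, 0 °C to 45 °C
Reagents that add atoms: none
Why: KOt-Bu in t-BuOH reversibly deprotonates the ketone, and the more substituted C4–C5 potassium enolate 24 displaces the primary tosylate at C6 by intramolecular SN2, the closest precedent being base-mediated cycloalkylation of 3-(4-sulfonyloxybutyl)-2-methylcyclohexanones to 9-methyl-cis-1-decalones. Ring B closes in the 6-exo-tet mode with the enolate double bond outside the new ring (6-(enolexo)-exo-tet). The new stereocentre C5 is controlled by C10: the electrophile must approach perpendicular to the enolate plane and the four-atom tether on C10 reaches only its own face, so C5–C6 forms cis to C10–C9 and the C5 methyl ends cis to H-10. The step needs C- over O-alkylation and C5 over C3 attack; both alternatives would close eight-membered rings, quaternary C9 leaves no other acidic site in the chain, and enolate equilibration in the protic medium should funnel material through the six-membered transition state. Elimination of the tosylate by the base is the competing process and is held back by the protic solvent and moderate temperature.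

Step 14
Reactants: 25 cis-fused decalone
Product: 26 4-methylidene decalin bearing the tetramethoxybenzyl group
Conditions: Ph3PCH3Br, KOt-Bu, toluene, 90 °C
Reagents that add atoms: methyltriphenylphosphonium bromide, C[P+](c1ccccc1)(c1ccccc1)c1ccccc1.[Br-]
Why: Wittig methylenation of the hindered α-quaternary ketone with methylenetriphenylphosphorane at elevated temperature, a standard solution for 4-oxo-5-methyldecalins; no stereocentre is affected.

Step 15
Reactants: 26 tetramethoxyarene
Product: 27 2,5-dimethoxy-3-alkyl-1,4-benzoquinone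
Conditions: (NH4)2Ce(NO3)6, MeCN/H2O, 0 °C
Reagents that add atoms: water, O
Why: Oxidative demethylation by tetravalent cerium (two one-electron oxidations with attack of water) gives the para-quinone; both para-dimethoxy pairs lead to the same quinone by symmetry and the isolated exocyclic alkene should survive.

Step 16
Reactants: 27 dimethoxyquinone
Product: 28 2-hydroxy-5-methoxy-3-{[(1R,2R,4aR,8aS)-1,2,4a-trimethyl-5-methylidenedecahydronaphthalen-1-yl]methyl}cyclohexa-2,5-diene-1,4-dione (target)
Conditions: KOH (aq.), MeOH, rt; then dilute HCl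
Reagents that add atoms: potassium hydroxide, [K+].[OH-]
Why: Saponification of a vinylogous ester by addition–elimination: the methoxy group flanked by the alkyl-bearing carbon and a carbonyl is twisted out of conjugation and should be the more electrophilic, and the vinylogous carboxylate formed deactivates the second methoxy group, so mono-hydrolysis next to the side chain is expected.

**Compound list**

1 | methyl (R)-3-methylglutarate | COC(=O)C[C@H](C)CC(=O)O | starting material
2 | methyl (R)-5-hydroxy-3-methylpentanoate | COC(=O)C[C@H](C)CCO | intermediate (not isolated)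
3 | (R)-4-methyltetrahydro-2H-pyran-2-one | O=C1C[C@H](C)CCO1 | intermediate
4 | O-methyl lactonium tetrafluoroborate of 3 | COC1=[O+]CC[C@@H](C)C1.F[B-](F)(F)F | intermediate (not isolated)
5 | (R)-2,2-dimethoxy-4-methyltetrahydro-2H-pyran | COC1(OC)C[C@H](C)CCO1 | intermediate
6 | 2-methylcyclohex-2-en-1-one | CC1=CCCCC1=O | starting material
7 | (S)-2-methylcyclohex-2-en-1-ol | O[C@H]1CCCC=C1C | intermediate
8 | mixed ortholactone, (4R)-2-methoxy-4-methyl-2-[(1S)-2-methylcyclohex-2-en-1-yloxy]tetrahydro-2H-pyran | COC1(O[C@H]2CCCC=C2C)C[C@H](C)CCO1 | intermediate (not isolated)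
9 | cyclic ketene acetal, (4R)-4-methyl-6-[(1S)-2-methylcyclohex-2-en-1-yloxy]-3,4-dihydro-2H-pyran | C[C@@H]1CCOC(O[C@H]2CCCC=C2C)=C1 | intermediate (not isolated)
10 | (3R,4R)-4-methyl-3-[(1S)-2-methylcyclohex-2-en-1-yl]tetrahydro-2H-pyran-2-one (3-epimer tolerated) | CC1=CCCC[C@H]1[C@H]2[C@H](C)CCOC2=O | intermediate
11 | 1,2,4,5-tetramethoxybenzene | COc1cc(OC)c(OC)cc1OC | starting material
12 | (2,3,5,6-tetramethoxyphenyl)lithium | [Li]c1c(OC)c(OC)cc(OC)c1OC | intermediate (not isolated)
13 | (2,3,5,6-tetramethoxyphenyl)methanol | OCc1c(OC)c(OC)cc(OC)c1OC | intermediate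
14 | 3-(bromomethyl)-1,2,4,5-tetramethoxybenzene | BrCc1c(OC)c(OC)cc(OC)c1OC | intermediate
15 | lithium enolate of lactone 10 | [Li]OC1=C([C@@H]2CCCC=C2C)[C@H](C)CCO1 | intermediate (not isolated)
16 | benzylated lactone, benzyl trans to the 4-methyl, C8/C9/C10 as in the target | CC1=CCCC[C@H]1[C@]2(Cc3c(OC)c(OC)cc(OC)c3OC)[C@H](C)CCOC2=O | intermediate
17 | lactol of 16 (anomer mixture) | CC1=CCCC[C@H]1[C@]2(Cc3c(OC)c(OC)cc(OC)c3OC)[C@H](C)CCOC2O | intermediate
18 | hydrazone of the open hydroxy aldehyde | CC1=CCCC[C@H]1[C@](C=NN)(Cc2c(OC)c(OC)cc(OC)c2OC)[C@H](C)CCO | intermediate (not isolated)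
19 | primary alcohol, C9 bearing CH3, CH2Ar and the cyclohexenyl ring | CC1=CCCC[C@H]1[C@](C)(Cc2c(OC)c(OC)cc(OC)c2OC)[C@H](C)CCO | intermediate
20 | tosylate of 19 | CC1=CCCC[C@H]1[C@](C)(Cc2c(OC)c(OC)cc(OC)c2OC)[C@H](C)CCOS(=O)(=O)c2ccc(C)cc2 | intermediate
21 | C4 alkylborane (boron and C5–H syn, anti to the C10 substituent) | B[C@@H]1CCC[C@@H]([C@](C)(Cc2c(OC)c(OC)cc(OC)c2OC)[C@H](C)CCOS(=O)(=O)c2ccc(C)cc2)[C@H]1C | intermediate (not isolated)
22 | C4 secondary alcohol | O[C@@H]1CCC[C@@H]([C@](C)(Cc2c(OC)c(OC)cc(OC)c2OC)[C@H](C)CCOS(=O)(=O)c2ccc(C)cc2)[C@H]1C | intermediate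
23 | keto tosylate (C5 epimerisable) | O=C1CCC[C@@H]([C@](C)(Cc2c(OC)c(OC)cc(OC)c2OC)[C@H](C)CCOS(=O)(=O)c2ccc(C)cc2)[C@H]1C | intermediate
24 | C4–C5 potassium enolate of 23 | [K]OC1=C(C)[C@H]([C@](C)(Cc2c(OC)c(OC)cc(OC)c2OC)[C@H](C)CCOS(=O)(=O)c2ccc(C)cc2)CCC1 | intermediate (not isolated)
25 | cis-fused decalone (C4=O; 5-Me cis to H-10) | O=C1CCC[C@H]2[C@](C)(Cc3c(OC)c(OC)cc(OC)c3OC)[C@H](C)CC[C@@]12C | intermediate
26 | 4-methylidene decalin with tetramethoxybenzyl group | C=C1CCC[C@H]2[C@](C)(Cc3c(OC)c(OC)cc(OC)c3OC)[C@H](C)CC[C@@]12C | intermediate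
27 | 2,5-dimethoxy-3-alkyl-1,4-benzoquinone | C=C1CCC[C@H]2[C@](C)(CC3=C(OC)C(=O)C=C(OC)C3=O)[C@H](C)CC[C@@]12C | intermediate
28 | 2-hydroxy-5-methoxy-3-{[(1R,2R,4aR,8aS)-1,2,4a-trimethyl-5-methylidenedecahydronaphthalen-1-yl]methyl}cyclohexa-2,5-diene-1,4-dione | C=C1CCC[C@H]2[C@](C)(CC3=C(O)C(=O)C=C(OC)C3=O)[C@H](C)CC[C@@]12C | target

**Count.** Total: 16 steps. Longest linear sequence: 13 steps (1, 2, 4, 7–16).

**Steps most likely to fail**

Step 13. The cyclisation may stall because C5 is a hindered nucleophile, so that base-induced elimination of the tosylate or attack of tert-butoxide on C6 takes over. The fallback closes the same bond by an aldol addition and sets out from 19. Hydroboration–oxidation (BH3·THF; NaOH, H2O2) should give the diol F1, and Dess–Martin oxidation the keto aldehyde F2. Acid-mediated intramolecular aldol addition (TsOH, benzene, rt) of the C5 enol to the C6 aldehyde should give the cis-fused β-hydroxy ketone F3, which cannot dehydrate at quaternary C5. Its thiocarbonylimidazolide F4 (1,1'-thiocarbonyldiimidazole, DMAP) is reduced with Bu3SnH/AIBN (Barton–McCombie), and the route is rejoined at 25.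

Step 4. The rearrangement may fail through slow formation of the ketene acetal or acid-induced dehydration of the allylic alcohol. The fallback is an Ireland–Claisen rearrangement and sets out from 3 and 7. Lactone 3 is saponified and silylated (KOH; t-BuMe2SiCl, imidazole; K2CO3, MeOH) to the silyloxy acid F5, which is esterified with 7 (DCC, DMAP) to the allylic ester F6. Rearrangement of its silyl ketene acetal (LiN(i-Pr)2, Me3SiCl, THF, −78 °C to rt) should give the acid F7 with the same suprafacial transfer to C10. Bu4NF then TsOH closes the lactone, and the route is rejoined at 10 (as a C9 epimer mixture that converges in step 7).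

Step 16. Hydrolysis may take place at the other methoxy group or at both. The fallback sets out from 27: exhaustive saponification (NaOH, aq. MeOH, 50 °C) should give the dihydroxyquinone F8. Mono-O-methylation of the less hindered hydroxyl remote from the side chain (Me3SiCHN2, 1 equiv, MeOH/toluene, 0 °C) then rejoins the route at 28.

**Further compounds**

F1 | step 13 | diol (C4 secondary and C6 primary alcohol) | O[C@@H]1CCC[C@@H]([C@](C)(Cc2c(OC)c(OC)cc(OC)c2OC)[C@H](C)CCO)[C@H]1C
F2 | step 13 | keto aldehyde | O=C1CCC[C@@H]([C@](C)(Cc2c(OC)c(OC)cc(OC)c2OC)[C@H](C)CC=O)[C@H]1C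
F3 | step 13 | cis-fused β-hydroxy ketone (C6 carbinol) | O=C1CCC[C@H]2[C@](C)(Cc3c(OC)c(OC)cc(OC)c3OC)[C@H](C)CC(O)[C@@]12C
F4 | step 13 | thiocarbonylimidazolide of F3 | O=C1CCC[C@H]2[C@](C)(Cc3c(OC)c(OC)cc(OC)c3OC)[C@H](C)CC(OC(=S)n3ccnc3)[C@@]12C
F5 | step 4 | (R)-5-(tert-butyldimethylsilyloxy)-3-methylpentanoic acid | OC(=O)C[C@H](C)CCO[Si](C)(C)C(C)(C)C
F6 | step 4 | (S)-2-methylcyclohex-2-en-1-yl ester of F5 | CC1=CCCC[C@@H]1OC(=O)C[C@H](C)CCO[Si](C)(C)C(C)(C)C
F7 | step 4 | Ireland–Claisen acid (C9 epimer mixture) | CC1=CCCC[C@H]1C(C(O)=O)[C@H](C)CCO[Si](C)(C)C(C)(C)C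
F8 | step 16 | 2,5-dihydroxy-3-alkyl-1,4-benzoquinone | C=C1CCC[C@H]2[C@](C)(CC3=C(O)C(=O)C=C(O)C3=O)[C@H](C)CC[C@@]12C
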